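**Retrosynthetic overview**
- The target comes from its octamethyl ether, which carries one free OH on ring C, by a single global O-demethylation.
- Key disconnection, made last: the C–D biaryl bond. Both carbons are innately nucleophilic phloroglucinol CH positions. Ring C is therefore oxidised with PhI(OAc)2 to a phenoxenium ion (the aromatic counterpart of an enolonium ion), and 1,3,5-trimethoxybenzene (ring D) attacks it.
- The A–B–C phenol comes from a Dakin oxidation of the corresponding benzaldehyde, which in turn comes from two Ullmann ether couplings (B–O–C, then A–O–B).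
- No ring is built. All four benzene rings are bought and joined in the order A + B, then C, then D.

Assumption: the SMILES holds no stereocentre and ring D is symmetric about the biaryl axis, so the target is achiral and no step needs stereocontrol.

**Route**

Step 1
Reactants: 1 5-methoxybenzene-1,3-diol (5-methoxyresorcinol, ring B); 2 1-bromo-3,5-dimethoxybenzene (ring A)
Product: 3 3-(3,5-dimethoxyphenoxy)-5-methoxyphenol
Conditions: 1 (3 equiv), CuI (10 mol %), picolinic acid (20 mol %), K3PO4 (2 equiv), DMSO, 90 °C, Ar
Reagents that add atoms: none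
Why: Ullmann diaryl ether synthesis, in which picolinate-ligated monovalent copper couples the aryl bromide with one phenoxide of the symmetric diol, the threefold excess of water-extractable 1 suppresses double arylation, and no stereocentre is formed.

Step 2
Reactants: 3 3-(3,5-dimethoxyphenoxy)-5-methoxyphenol; 4 4-bromo-3,5-dimethoxybenzaldehyde (ring C)
Product: 5 4-[3-(3,5-dimethoxyphenoxy)-5-methoxyphenoxy]-3,5-dimethoxybenzaldehyde
Conditions: 4 (1.2 equiv), CuI (15 mol %), picolinic acid (30 mol %), K3PO4 (2 equiv), DMSO, 100 °C, Ar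
Reagents that add atoms: none
Why: Ullmann diaryl ether synthesis with a ligand system suited to ortho-substituted partners, in which the para-formyl group activates the flanked C–Br bond, the unhindered electron-rich phenoxide of 3 is a good nucleophile, and the non-enolisable aldehyde tolerates K3PO4.

Step 3
Reactants: 5 4-[3-(3,5-dimethoxyphenoxy)-5-methoxyphenoxy]-3,5-dimethoxybenzaldehyde
Product: 7 4-[3-(3,5-dimethoxyphenoxy)-5-methoxyphenoxy]-3,5-dimethoxyphenol, via aryl formate 6 (not isolated)
Conditions: 30% aq H2O2 (1.5 equiv), H2SO4 (cat.), MeOH/CH2Cl2 3:1, rt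
Reagents that add atoms: hydrogen peroxide, OO
Why: Acid-catalysed Dakin oxidation (Baeyer–Villiger-type aryl migration), in which the para-aryloxy donor makes the aryl group migrate in the peroxyhemiacetal, formate 6 is methanolysed in the same flask, and the conditions are those that turn 3,4,5-trialkoxy- and 4-aryloxybenzaldehydes cleanly into phenols without touching aryl ethers.

Step 4
Reactants: 7 4-[3-(3,5-dimethoxyphenoxy)-5-methoxyphenoxy]-3,5-dimethoxyphenol; 8 1,3,5-trimethoxybenzene (ring D); 9 (diacetoxyiodo)benzene, PhI(OAc)2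
Product: 12 4-[3-(3,5-dimethoxyphenoxy)-5-methoxyphenoxy]-3,5-dimethoxy-2-(2,4,6-trimethoxyphenyl)phenol, via aryloxy-λ3-iodane 10 (not isolated), via arylated dienone 11 (not isolated)
Conditions: 8 (5 equiv), 9 (1.0 equiv, added over 30 min), (CF3)2CHOH/CH2Cl2 4:1, 4 Å MS, 0 °C, Ar
Reagents that add atoms: none
Why: Hypervalent-iodine oxidative phenol–arene cross-coupling (aromatic-ring umpolung), in which ligand exchange of 7 on the trivalent iodine of 9 gives 10, ionisation in the strongly ionising, non-nucleophilic fluoroalcohol expels PhI and acetate to leave a para-aryloxy-stabilised phenoxenium ion whose carbon ortho to the former phenol oxygen is now electrophilic, the nucleophilic CH of 8 attacks it (8 is in fivefold excess and richer than rings A and B, the two ortho sites of ring C are equivalent and the para site is blocked), and dienone 11 tautomerises to 12 so that its transient sp3 carbon vanishes and no stereocentre remains.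

Step 5
Reactants: 12 4-[3-(3,5-dimethoxyphenoxy)-5-methoxyphenoxy]-3,5-dimethoxy-2-(2,4,6-trimethoxyphenyl)phenol
Product: 13 3-[3-(3,5-dihydroxyphenoxy)-5-hydroxyphenoxy]-[1,1'-biphenyl]-2,2',4,4',6,6'-hexol (target, achiral)
Conditions: BBr3 (16 equiv), CH2Cl2, −78 °C to rt; then ice-water; EtOAc extraction, Sephadex LH-20 under Ar
Reagents that add atoms: none
Why: Lewis-acid aryl methyl ether cleavage with BBr3, in which bromide attacks only the methyl carbons of the eight boron-complexed OMe groups, while the two diaryl ether bonds and the biaryl bond have no sp3 carbon to attack and stay intact.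

**Compound list**
1 | 5-methoxybenzene-1,3-diol (5-methoxyresorcinol) | COc1cc(O)cc(O)c1 | starting material
2 | 1-bromo-3,5-dimethoxybenzene | COc1cc(Br)cc(OC)c1 | starting material
3 | 3-(3,5-dimethoxyphenoxy)-5-methoxyphenol | COc1cc(O)cc(Oc2cc(OC)cc(OC)c2)c1 | intermediate
4 | 4-bromo-3,5-dimethoxybenzaldehyde | COc1cc(C=O)cc(OC)c1Br | starting material
5 | 4-[3-(3,5-dimethoxyphenoxy)-5-methoxyphenoxy]-3,5-dimethoxybenzaldehyde | COc1cc(Oc2cc(OC)cc(OC)c2)cc(Oc2c(OC)cc(C=O)cc2OC)c1 | intermediate
6 | 4-[3-(3,5-dimethoxyphenoxy)-5-methoxyphenoxy]-3,5-dimethoxyphenyl formate (formed in the flask) | COc1cc(Oc2cc(OC)cc(OC)c2)cc(Oc2c(OC)cc(OC=O)cc2OC)c1 | intermediate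
7 | 4-[3-(3,5-dimethoxyphenoxy)-5-methoxyphenoxy]-3,5-dimethoxyphenol | COc1cc(Oc2cc(OC)cc(OC)c2)cc(Oc2c(OC)cc(O)cc2OC)c1 | intermediate
8 | 1,3,5-trimethoxybenzene | COc1cc(OC)cc(OC)c1 | starting material
9 | (diacetoxyiodo)benzene, PhI(OAc)2 | CC(=O)OI(OC(C)=O)c1ccccc1 | starting material
10 | acetoxy{4-[3-(3,5-dimethoxyphenoxy)-5-methoxyphenoxy]-3,5-dimethoxyphenoxy}(phenyl)-λ3-iodane (formed in the flask) | CC(=O)OI(Oc1cc(OC)c(Oc2cc(OC)cc(Oc3cc(OC)cc(OC)c3)c2)c(OC)c1)c1ccccc1 | intermediate
11 | 4-[3-(3,5-dimethoxyphenoxy)-5-methoxyphenoxy]-3,5-dimethoxy-6-(2,4,6-trimethoxyphenyl)cyclohexa-2,4-dien-1-one (formed in the flask, racemic at the transient C6) | COC1=CC(=O)C(c2c(OC)cc(OC)cc2OC)C(OC)=C1Oc1cc(OC)cc(Oc2cc(OC)cc(OC)c2)c1 | intermediate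
12 | 4-[3-(3,5-dimethoxyphenoxy)-5-methoxyphenoxy]-3,5-dimethoxy-2-(2,4,6-trimethoxyphenyl)phenol | COc1cc(OC)c(-c2c(O)cc(OC)c(Oc3cc(OC)cc(Oc4cc(OC)cc(OC)c4)c3)c2OC)c(OC)c1 | intermediate
13 | 3-[3-(3,5-dihydroxyphenoxy)-5-hydroxyphenoxy]-[1,1'-biphenyl]-2,2',4,4',6,6'-hexol (CNP0133338.0) | Oc1cc(O)cc(Oc2cc(O)cc(Oc3c(O)cc(O)c(-c4c(O)cc(O)cc4O)c3O)c2)c1 | target

**Totals**
Total step count: 5. Longest linear sequence: 5 (1 → 3 → 5 → 7 → 12 → 13).

**The three steps most likely to fail**

**Step 4 (highest risk).**
- Adventitious water can capture the phenoxenium ion at its aryloxy-bearing carbon, which would shed the A–B phenol.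
- Ring A or ring B of a second molecule can capture the ion instead of 8.
- Product 12 can be oxidised further.
- Oxidant 9 can be consumed by 8.
- Methanol is kept out on purpose, because a mixed aryl methyl quinone ketal would ionise with loss of the aryloxy group.

Fallback: it sets out from 7 and 8 and comes back at 12, and it moves the polarity reversal from ring C to ring D. Compound 8 is plumbylated directly with Pb(OAc)4 (CHCl3, rt) to 2,4,6-trimethoxyphenyllead triacetate F1, an aryl cation equivalent of tetravalent lead. F1 then arylates the ortho carbon of phenol 7 by ligand coupling within the lead coordination sphere (pyridine, CHCl3, 40 °C, Pinhey arylation). This gives 12 without any free cation that water or rings A and B could intercept.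

**Step 2.** The bromide sits between two methoxy groups, so the copper cycle may stall, or the aryl bromide may simply be reduced.

Fallback: it sets out from 3 and comes back at 5, and it gives up both copper and the bromide. Purchased syringaldehyde (4-hydroxy-3,5-dimethoxybenzaldehyde) is converted with Tf2O/pyridine (CH2Cl2, 0 °C) into 4-formyl-2,6-dimethoxyphenyl trifluoromethanesulfonate F2. F2 is joined to 3 by zerovalent-palladium C–O cross-coupling (Pd2(dba)3, t-BuXPhos, K3PO4, toluene, 100 °C). In that cycle the electron-poor, doubly ortho-substituted aryl ligand and the electron-rich phenoxide both speed the C–O reductive elimination.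

**Step 5.** Eight cleavages must all go to completion. The free nonaphenol is very polar, binds boron residues and oxidises in air, so isolation is the likely point of loss.

Fallback: it sets out from 12 and comes back at 13. The crude material from the BBr3 cleavage is not purified. It is peracetylated at once (Ac2O, pyridine, DMAP (cat.), rt) to the air-stable, silica-chromatographable nonaacetate F3. F3 also allows under-cleaved material to be separated. Pure F3 is then unmasked by base-catalysed transesterification under argon (K2CO3 (cat.), degassed MeOH, 0 °C, then acidic ion-exchange resin and evaporation), which gives 13 with only volatile side products.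

**Further compounds**
F1 | step 4 | 2,4,6-trimethoxyphenyllead triacetate | COc1cc(OC)c([Pb](OC(C)=O)(OC(C)=O)OC(C)=O)c(OC)c1
F2 | step 2 | 4-formyl-2,6-dimethoxyphenyl trifluoromethanesulfonate | COc1cc(C=O)cc(OC)c1OS(=O)(=O)C(F)(F)F
F3 | step 5 | nonaacetate of 13 | CC(=O)Oc1cc(OC(C)=O)cc(Oc2cc(OC(C)=O)cc(Oc3c(OC(C)=O)cc(OC(C)=O)c(-c4c(OC(C)=O)cc(OC(C)=O)cc4OC(C)=O)c3OC(C)=O)c2)c1
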